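**Retrosynthetic overview**
- The C9 carbinol comes last, by reagent-controlled reduction of a 9-ketone; the C3 ester comes from Mitsunobu inversion of a 3-epi alcohol with (2R)-2-methylbutanoic acid.
- The ten-membered carbocycle and the γ-lactone are made in one flask: anionic oxy-Cope ring expansion of a 1,6-dialkenylcyclohex-2-en-1-ol (forms C6–C7, cleaves C4–C9), then acid-triggered desilylation, ortho ester opening and lactonisation.
- The rearrangement substrate is joined from an (E)-alkenyllithium (C7, C8, C11–C13; C12 masked as an ortho ester, C11 from Roche ester) and a ring-A enone whose E-silyl enol ether supplies C5/C6.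
- The ring-A enone comes from 2-methylcyclohexane-1,3-dione: allylation, desymmetrising reduction, methylation, dehydrogenation, ozonolysis, enol silylation.
- Ring order: six-membered ring A (a sacrificial template, present from the starting dione), then the ten-membered ring and the lactone together.

Assumption: ten-membered compounds are numbered as germacranes (C1=C10 with C14 on C10; C3 and C9 oxygenated; C4=C5 with C15 on C4; lactone O on C6; C7 bears C11; C13 methyl on C11; C12 carbonyl).
Assumption: the (R,R)-TsDPEN ruthenium catalyst is taken to give the (2R,3R) ketol (the antipode of the baker's-yeast product); if the sense is the reverse, the (S,S) ligand is used.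

**Route**

Step 1
Reactants: 1 2-methylcyclohexane-1,3-dione; 2 allyl bromide
Product: 3 2-methyl-2-(prop-2-en-1-yl)cyclohexane-1,3-dione
Conditions: 1 M aq. NaOH, rt
Reagents that add atoms: none
Why: C-alkylation of the 1,3-dione enolate creates the methyl-bearing quaternary carbon (future C4) and brings in the two carbons that become C5 and C6, with no stereocentre yet.

Step 2
Reactants: 3
Product: 4 (2R,3R)-3-hydroxy-2-methyl-2-(prop-2-en-1-yl)cyclohexan-1-one
Conditions: RuCl(p-cymene)[(R,R)-TsDPEN] (1 mol %), HCO2H/Et3N 5:2, rt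
Reagents that add atoms: none
Why: Noyori-type asymmetric transfer hydrogenation desymmetrises the prochiral dione, the catalyst choosing one enantiotopic carbonyl and hydride arriving anti to the larger allyl group, which sets the carbinol (future C3) and the quaternary centre (future C4) with OH cis to allyl.

Step 3
Reactants: 4
Product: 5 (2R,3R)-3-[(tert-butyldimethylsilyl)oxy]-2-methyl-2-(prop-2-en-1-yl)cyclohexan-1-one
Conditions: TBSOTf, 2,6-lutidine, CH2Cl2, 0 °C
Reagents that add atoms: tert-butyldimethylsilyl triflate CC(C)(C)[Si](C)(C)OS(=O)(=O)C(F)(F)F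
Why: Silyl ether formation protects the hindered secondary alcohol for the enolate and organolithium chemistry that follows, and no stereocentre is touched.

Step 4
Reactants: 5
Product: 7 (2R,3R)-3-[(tert-butyldimethylsilyl)oxy]-2,6-dimethyl-2-(prop-2-en-1-yl)cyclohexan-1-one (both C6 epimers), via lithium enolate 6 (not isolated)
Conditions: LiN(iPr)2, THF, −78 °C; MeI, −78 to 0 °C
Reagents that add atoms: iodomethane CI
Why: Enolate alkylation can occur only at C6 because the other α-carbon is quaternary, and the new methyl centre (future C14 on C10) becomes sp2 in the next step so its configuration is irrelevant.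

Step 5
Reactants: 7
Product: 9 (5R,6R)-5-[(tert-butyldimethylsilyl)oxy]-2,6-dimethyl-6-(prop-2-en-1-yl)cyclohex-2-en-1-one, via trimethylsilyl enol ether 8 (not isolated)
Conditions: LiN(iPr)2, Me3SiCl, THF, −78 °C; then IBX·MPO (4-methoxypyridine N-oxide), DMSO, rt
Reagents that add atoms: none
Why: Regiodefined silyl enol ether formation followed by IBX dehydrogenation (Nicolaou) gives the 2-methyl enone whose ring double bond is the future 1(10)Z alkene, and a palladium-free oxidant avoids cyclisation onto the allyl group.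

Step 6
Reactants: 9
Product: 11 2-[(1R,6R)-6-[(tert-butyldimethylsilyl)oxy]-1,3-dimethyl-2-oxocyclohex-3-en-1-yl]acetaldehyde, via ozonide 10 (not isolated)
Conditions: O3, CH2Cl2, −78 °C (Sudan red 7B end point); PPh3, −78 °C to rt
Reagents that add atoms: ozone O=[O+][O-]
Why: Ozonolysis with an indicator dye cleaves the electron-rich terminal alkene faster than the electron-poor trisubstituted enone alkene and leaves the two-carbon aldehyde arm (C5–C6).

Step 7
Reactants: 11
Product: 12 (5R,6R)-5-[(tert-butyldimethylsilyl)oxy]-6-[(E)-2-[(tert-butyldimethylsilyl)oxy]ethenyl]-2,6-dimethylcyclohex-2-en-1-one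
Conditions: TBSOTf (1.1 equiv), Et3N, CH2Cl2, −78 to 0 °C
Reagents that add atoms: tert-butyldimethylsilyl triflate CC(C)(C)[Si](C)(C)OS(=O)(=O)C(F)(F)F
Why: Soft enolisation (O-silylation then deprotonation by the amine) affects only the aldehyde because the ketone has no α-hydrogen, and the E geometry is an expectation rather than a precedent: the neopentyl-type aldehyde should react through its H-eclipsed conformer, putting the quaternary carbon trans to OSi, which is also the thermodynamically preferred isomer.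

Step 8
Reactants: 13 methyl (2R)-3-hydroxy-2-methylpropanoate
Product: 14 methyl (2R)-3-[(tert-butyldiphenylsilyl)oxy]-2-methylpropanoate
Conditions: TBDPSCl, imidazole, CH2Cl2, rt
Reagents that add atoms: tert-butyl(chloro)diphenylsilane CC(C)(C)[Si](Cl)(c1ccccc1)c1ccccc1
Why: Silyl protection of the primary alcohol of the Roche ester, whose stereocentre becomes C11 (11R) and is never exposed to epimerising conditions.

Step 9
Reactants: 14
Product: 15 (3-methyloxetan-3-yl)methyl (2R)-3-[(tert-butyldiphenylsilyl)oxy]-2-methylpropanoate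
Conditions: (3-methyloxetan-3-yl)methanol (3 equiv), Ti(OiPr)4 (10 mol %), toluene, 100 °C, MeOH removed
Reagents that add atoms: (3-methyloxetan-3-yl)methanol CC1(CO)COC1
Why: Titanate-catalysed transesterification under non-basic conditions exchanges methyl for the oxetanylmethyl group without epimerising the α-centre.

Step 10
Reactants: 15
Product: 16 tert-butyl{[(2R)-2-(4-methyl-2,6,7-trioxabicyclo[2.2.2]octan-1-yl)propyl]oxy}diphenylsilane
Conditions: BF3·OEt2 (0.25 equiv), CH2Cl2, −15 °C; Et3N
Reagents that add atoms: none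
Why: Corey's Lewis-acid rearrangement of an oxetanyl ester gives the bicyclic ortho ester, which masks C12 at the acid oxidation level and removes the acidity of the C11 hydrogen.

Step 11
Reactants: 16
Product: 17 (2R)-2-(4-methyl-2,6,7-trioxabicyclo[2.2.2]octan-1-yl)propan-1-ol
Conditions: Bu4NF, THF, 0 °C to rt
Reagents that add atoms: none
Why: Fluoride desilylation frees the primary alcohol, and the ortho ester is stable to fluoride and base.

Step 12
Reactants: 17
Product: 18 (2R)-2-(4-methyl-2,6,7-trioxabicyclo[2.2.2]octan-1-yl)propanal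
Conditions: Pr4N[RuO4] (5 mol %), NMO, 4 Å MS, CH2Cl2, 0 °C; used crude
Reagents that add atoms: none
Why: Ley–Griffith oxidation is neutral, so the acid-labile ortho ester and the α-stereocentre of the aldehyde survive.

Step 13
Reactants: 18
Product: 19 1-[(2R,3E)-4-iodobut-3-en-2-yl]-4-methyl-2,6,7-trioxabicyclo[2.2.2]octane
Conditions: CrCl2, CHI3, THF, 0 °C to rt
Reagents that add atoms: iodoform IC(I)I
Why: Takai olefination turns the aldehyde into the (E)-vinyl iodide with high E selectivity and without epimerising the adjacent centre.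

Step 14
Reactants: 19 1-[(2R,3E)-4-iodobut-3-en-2-yl]-4-methyl-2,6,7-trioxabicyclo[2.2.2]octane; 12 (5R,6R)-5-[(tert-butyldimethylsilyl)oxy]-6-[(E)-2-[(tert-butyldimethylsilyl)oxy]ethenyl]-2,6-dimethylcyclohex-2-en-1-one
Product: 21 (1S,5R,6R)-5-[(tert-butyldimethylsilyl)oxy]-6-[(E)-2-[(tert-butyldimethylsilyl)oxy]ethenyl]-2,6-dimethyl-1-[(1E,3R)-3-(4-methyl-2,6,7-trioxabicyclo[2.2.2]octan-1-yl)but-1-en-1-yl]cyclohex-2-en-1-ol, via alkenyllithium 20 (not isolated)
Conditions: 19, t-BuLi (2 equiv), Et2O, −78 °C; then 12, THF, −78 to −40 °C; H2O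
Reagents that add atoms: none
Why: Iodine–lithium exchange with retention of the E geometry and 1,2-addition to the hindered, non-enolisable enone, where axial attack anti to the pseudo-axial silyloxyvinyl group should give the 1S carbinol (alkenyl groups trans), although either carbinol epimer can reach a chair transition state with C3 pseudo-equatorial in the next step.

Step 15
Reactants: 21
Product: 26 (3R,6S,7S,11R)-3-hydroxy-9-oxogermacra-1(10)Z,4E-dien-12,6-olide, via potassium alkoxide 22 (not isolated), via ten-membered potassium enolate 23 (not isolated), via bis-silyl keto ortho ester 24 (not isolated), via dihydroxy keto ester 25 (not isolated)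
Conditions: KH, 18-crown-6, THF, 0 °C to rt; AcOH, −78 °C; then 48% aq. HF, MeCN, rt
Reagents that add atoms: water O
Why: Anion-accelerated oxy-Cope ring expansion and, in the same flask, acid-mediated desilylation, ortho ester hydrolysis and lactonisation: a chair transition state with the C4–C3 ring bond pseudo-equatorial and both E alkene termini equatorial forms C6–C7 as 6S,7S (H6 and H7 anti, trans-fused lactone), gives the 4E alkene, keeps the ring alkene as 1(10)Z and leaves the preset 11R centre untouched, so the ten-membered carbocycle and the γ-lactone arise together.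

Step 16
Reactants: 26 (3R,6S,7S,11R)-3-hydroxy-9-oxogermacra-1(10)Z,4E-dien-12,6-olide; 27 (2R)-2-methylbutanoic acid
Product: 28 (3S,6S,7S,11R)-3-[(2R)-2-methylbutanoyloxy]-9-oxogermacra-1(10)Z,4E-dien-12,6-olide
Conditions: PPh3, DIAD, toluene, 0 °C to rt
Reagents that add atoms: none
Why: Mitsunobu esterification, in which SN2 displacement of the oxyphosphonium by the carboxylate inverts the allylic C3 centre from R to S and installs the ester in the same operation.

Step 17
Reactants: 28
Product: 29 (3S,6S,7S,9S,11R)-9-hydroxy-3-[(2R)-2-methylbutanoyloxy]germacra-1(10)Z,4E-dien-12,6-olide (target)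
Conditions: (R)-2-methyl-CBS-oxazaborolidine (0.3 equiv), catecholborane, toluene, −78 °C
Reagents that add atoms: none
Why: Corey–Bakshi–Shibata reduction, in which the (R)-oxazaborolidine treats the alkenyl side (C10) of the enone as the large group and delivers hydride to give the 9S allylic alcohol under reagent control, leaving the lactone and the ester intact.

**Compound list**
1 | 2-methylcyclohexane-1,3-dione | CC1C(=O)CCCC1=O | starting material
2 | allyl bromide (3-bromoprop-1-ene) | C=CCBr | starting material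
3 | 2-methyl-2-(prop-2-en-1-yl)cyclohexane-1,3-dione | C=CCC1(C)C(=O)CCCC1=O | intermediate
4 | (2R,3R)-3-hydroxy-2-methyl-2-(prop-2-en-1-yl)cyclohexan-1-one (OH cis to allyl) | O=C1CCC[C@@H](O)[C@@]1(C)CC=C | intermediate
5 | (2R,3R)-3-[(tert-butyldimethylsilyl)oxy]-2-methyl-2-(prop-2-en-1-yl)cyclohexan-1-one | O=C1CCC[C@@H](O[Si](C)(C)C(C)(C)C)[C@@]1(C)CC=C | intermediate
6 | lithium (5R,6R)-5-[(tert-butyldimethylsilyl)oxy]-6-methyl-6-(prop-2-en-1-yl)cyclohex-1-en-1-olate | [Li]OC1=CCC[C@@H](O[Si](C)(C)C(C)(C)C)[C@@]1(C)CC=C | intermediate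
7 | (2R,3R)-3-[(tert-butyldimethylsilyl)oxy]-2,6-dimethyl-2-(prop-2-en-1-yl)cyclohexan-1-one (C6 epimers) | O=C1C(C)CC[C@@H](O[Si](C)(C)C(C)(C)C)[C@@]1(C)CC=C | intermediate
8 | tert-butyl{[(1R,2R)-2,4-dimethyl-2-(prop-2-en-1-yl)-3-[(trimethylsilyl)oxy]cyclohex-3-en-1-yl]oxy}dimethylsilane | C[Si](C)(C)OC1=C(C)CC[C@@H](O[Si](C)(C)C(C)(C)C)[C@@]1(C)CC=C | intermediate
9 | (5R,6R)-5-[(tert-butyldimethylsilyl)oxy]-2,6-dimethyl-6-(prop-2-en-1-yl)cyclohex-2-en-1-one | O=C1C(C)=CC[C@@H](O[Si](C)(C)C(C)(C)C)[C@@]1(C)CC=C | intermediate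
10 | (5R,6R)-5-[(tert-butyldimethylsilyl)oxy]-2,6-dimethyl-6-[(1,2,4-trioxolan-3-yl)methyl]cyclohex-2-en-1-one (ozonide, epimers at the trioxolane carbon) | O=C1C(C)=CC[C@@H](O[Si](C)(C)C(C)(C)C)[C@@]1(C)CC2OCOO2 | intermediate
11 | 2-[(1R,6R)-6-[(tert-butyldimethylsilyl)oxy]-1,3-dimethyl-2-oxocyclohex-3-en-1-yl]acetaldehyde | O=C1C(C)=CC[C@@H](O[Si](C)(C)C(C)(C)C)[C@@]1(C)CC=O | intermediate
12 | (5R,6R)-5-[(tert-butyldimethylsilyl)oxy]-6-[(E)-2-[(tert-butyldimethylsilyl)oxy]ethenyl]-2,6-dimethylcyclohex-2-en-1-one | O=C1C(C)=CC[C@@H](O[Si](C)(C)C(C)(C)C)[C@@]1(C)/C=C/O[Si](C)(C)C(C)(C)C | intermediate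
13 | methyl (2R)-3-hydroxy-2-methylpropanoate ((R)-Roche ester) | OC[C@@H](C)C(=O)OC | starting material
14 | methyl (2R)-3-[(tert-butyldiphenylsilyl)oxy]-2-methylpropanoate | CC(C)(C)[Si](c1ccccc1)(c1ccccc1)OC[C@@H](C)C(=O)OC | intermediate
15 | (3-methyloxetan-3-yl)methyl (2R)-3-[(tert-butyldiphenylsilyl)oxy]-2-methylpropanoate | CC(C)(C)[Si](c1ccccc1)(c1ccccc1)OC[C@@H](C)C(=O)OCC1(C)COC1 | intermediate
16 | tert-butyl{[(2R)-2-(4-methyl-2,6,7-trioxabicyclo[2.2.2]octan-1-yl)propyl]oxy}diphenylsilane | CC(C)(C)[Si](c1ccccc1)(c1ccccc1)OC[C@@H](C)C12OCC(C)(CO1)CO2 | intermediate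
17 | (2R)-2-(4-methyl-2,6,7-trioxabicyclo[2.2.2]octan-1-yl)propan-1-ol | OC[C@@H](C)C12OCC(C)(CO1)CO2 | intermediate
18 | (2R)-2-(4-methyl-2,6,7-trioxabicyclo[2.2.2]octan-1-yl)propanal | O=C[C@@H](C)C12OCC(C)(CO1)CO2 | intermediate
19 | 1-[(2R,3E)-4-iodobut-3-en-2-yl]-4-methyl-2,6,7-trioxabicyclo[2.2.2]octane | I/C=C/[C@@H](C)C12OCC(C)(CO1)CO2 | intermediate
20 | [(1E,3R)-3-(4-methyl-2,6,7-trioxabicyclo[2.2.2]octan-1-yl)but-1-en-1-yl]lithium | [Li]/C=C/[C@@H](C)C12OCC(C)(CO1)CO2 | intermediate
21 | (1S,5R,6R)-5-[(tert-butyldimethylsilyl)oxy]-6-[(E)-2-[(tert-butyldimethylsilyl)oxy]ethenyl]-2,6-dimethyl-1-[(1E,3R)-3-(4-methyl-2,6,7-trioxabicyclo[2.2.2]octan-1-yl)but-1-en-1-yl]cyclohex-2-en-1-ol | O[C@@]1(/C=C/[C@@H](C)C23OCC(C)(CO2)CO3)C(C)=CC[C@@H](O[Si](C)(C)C(C)(C)C)[C@@]1(C)/C=C/O[Si](C)(C)C(C)(C)C | intermediate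
22 | potassium alkoxide of 21 | [K]O[C@@]1(/C=C/[C@@H](C)C23OCC(C)(CO2)CO3)C(C)=CC[C@@H](O[Si](C)(C)C(C)(C)C)[C@@]1(C)/C=C/O[Si](C)(C)C(C)(C)C | intermediate
23 | potassium (3R,6S,7S)-3,6-bis[(tert-butyldimethylsilyl)oxy]-7-[(1R)-1-(4-methyl-2,6,7-trioxabicyclo[2.2.2]octan-1-yl)ethyl]cyclodeca-1(10)Z,4E,8-trien-9-olate, germacrane numbering (C7 and C10 trans across C8=C9) | CC(C)(C)[Si](C)(C)O[C@@H]1C/C=C(/C)\C(O[K])=C\[C@@H]([C@@H](C)C23OCC(C)(CO2)CO3)[C@@H](/C=C/1C)O[Si](C)(C)C(C)(C)C | intermediate
24 | the 9-ketone of 23: (3R,6S,7S,11R)-3,6-bis[(tert-butyldimethylsilyl)oxy]-9-oxogermacra-1(10)Z,4E-diene with C12 as the 4-methyl-2,6,7-trioxabicyclo[2.2.2]octan-1-yl ortho ester | CC(C)(C)[Si](C)(C)O[C@@H]1C/C=C(/C)C(=O)C[C@@H]([C@@H](C)C23OCC(C)(CO2)CO3)[C@@H](/C=C/1C)O[Si](C)(C)C(C)(C)C | intermediate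
25 | 3-hydroxy-2-(hydroxymethyl)-2-methylpropyl (3R,6S,7S,11R)-3,6-dihydroxy-9-oxogermacra-1(10)Z,4E-dien-12-oate | O[C@@H]1C/C=C(/C)C(=O)C[C@@H]([C@@H](C)C(=O)OCC(C)(CO)CO)[C@@H](/C=C/1C)O | intermediate
26 | (3R,6S,7S,11R)-3-hydroxy-9-oxogermacra-1(10)Z,4E-dien-12,6-olide (trans-fused lactone, 3-epi alcohol) | O[C@@H]1C/C=C(/C)C(=O)C[C@@H]2[C@@H](/C=C/1C)OC(=O)[C@@H]2C | intermediate
27 | (2R)-2-methylbutanoic acid | CC[C@@H](C)C(=O)O | starting material
28 | (3S,6S,7S,11R)-3-[(2R)-2-methylbutanoyloxy]-9-oxogermacra-1(10)Z,4E-dien-12,6-olide | CC[C@@H](C)C(=O)O[C@H]1C/C=C(/C)C(=O)C[C@@H]2[C@@H](/C=C/1C)OC(=O)[C@@H]2C | intermediate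
29 | (3S,6S,7S,9S,11R)-9-hydroxy-3-[(2R)-2-methylbutanoyloxy]germacra-1(10)Z,4E-dien-12,6-olide = (3R,3aS,5S,6Z,9S,10E,11aS)-5-hydroxy-3,6,10-trimethyl-2-oxo-2,3,3a,4,5,8,9,11a-octahydrocyclodeca[b]furan-9-yl (2R)-2-methylbutanoate | CC[C@@H](C)C(=O)O[C@H]1C/C=C(/C)[C@@H](O)C[C@@H]2[C@@H](/C=C/1C)OC(=O)[C@@H]2C | target

**Step count**
Total: 17 steps. Longest linear sequence: 11 steps (steps 1–7, then 14–17); the side-chain branch is steps 8–13.

**Steps most likely to fail**

Step 15. The rearrangement could be upset by silyl transfer from the enol ether to the alkoxide or by leakage through a boat transition state, and the acid stage could damage the allylic alcohols before the lactone closes. The fallback separates the two ring closures and closes the lactone under non-acidic conditions; it does not rescue a failed rearrangement. It sets out from 21: the oxy-Cope is run alone (KH, 18-crown-6, THF; pH 7 buffer quench) and ketone 24 is isolated. Buffered hydrolysis (PPTS, THF/H2O, rt) opens only the ortho ester to the bis-silyl dihydroxy ester F1. Bu4NF buffered with AcOH in THF then removes both silyl groups, and the C6 alkoxide closes the lactone by acyl substitution, returning to the route at 26.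

Step 16. Mitsunobu inversion with an α-branched aliphatic acid on a medium-ring allylic alcohol may be slow, may give SN2' or elimination products, or may be blocked if the 3-OH sits as a transannular hemiketal on the C9 ketone. The fallback activates and displaces in two separate operations. It sets out from 26: MsCl and Et3N in CH2Cl2 at −20 °C give the mesylate F2, which is displaced with inversion by cesium (2R)-2-methylbutanoate (from 27 and Cs2CO3, with 18-crown-6 in toluene/DMF, rt), returning to the route at 28.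

Step 17. The conformation of the ten-membered Z-enone may override the oxazaborolidine and give the 9R alcohol or a mixture. The fallback accepts substrate control and corrects the centre afterwards. It sets out from 28: NaBH4 with CeCl3·7H2O in MeOH at −78 °C gives the substrate-preferred alcohol, taken to be the 9R alcohol F3. Mitsunobu reaction with formic acid (PPh3, DIAD, THF) inverts it to the 9S formate F4, and selective methanolysis of the formate (KHCO3, MeOH, 0 °C) leaves the 2-methylbutanoate and the lactone untouched and returns to the route at 29.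

Further compounds
F1 | step 15 | 3-hydroxy-2-(hydroxymethyl)-2-methylpropyl (3R,6S,7S,11R)-3,6-bis[(tert-butyldimethylsilyl)oxy]-9-oxogermacra-1(10)Z,4E-dien-12-oate | CC(C)(C)[Si](C)(C)O[C@@H]1C/C=C(/C)C(=O)C[C@@H]([C@@H](C)C(=O)OCC(C)(CO)CO)[C@@H](/C=C/1C)O[Si](C)(C)C(C)(C)C
F2 | step 16 | (3R,6S,7S,11R)-3-(methanesulfonyloxy)-9-oxogermacra-1(10)Z,4E-dien-12,6-olide | CS(=O)(=O)O[C@@H]1C/C=C(/C)C(=O)C[C@@H]2[C@@H](/C=C/1C)OC(=O)[C@@H]2C
F3 | step 17 | (3S,6S,7S,9R,11R)-9-hydroxy-3-[(2R)-2-methylbutanoyloxy]germacra-1(10)Z,4E-dien-12,6-olide | CC[C@@H](C)C(=O)O[C@H]1C/C=C(/C)[C@H](O)C[C@@H]2[C@@H](/C=C/1C)OC(=O)[C@@H]2C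
F4 | step 17 | (3S,6S,7S,9S,11R)-9-(formyloxy)-3-[(2R)-2-methylbutanoyloxy]germacra-1(10)Z,4E-dien-12,6-olide | CC[C@@H](C)C(=O)O[C@H]1C/C=C(/C)[C@@H](OC=O)C[C@@H]2[C@@H](/C=C/1C)OC(=O)[C@@H]2C
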